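## Retrosynthetic overview

1. Numbering: tetralin C1–C8a. Ring A is C4a–C8a, ring B is C1–C4 plus C4a and C8a, ring C is the aryl group on C1, and C9 and C10 are the CH2OH carbons on C2 and C3. C1 and C4 are both benzylic and sit on the neighbouring ring A atoms C8a and C4a. C2 and C3 are trans and each carries one oxidised carbon. Ring B is therefore the adduct of the o-quinodimethane C1=C8a–C4a=C4 with a fumarate.
2. End game: debenzylation ⇐ removal of the C1 oxygen by hydride delivered from a silane tethered to O9, on the face of C9 ⇐ reduction of both esters of the cycloadduct.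
3. Key disconnection at C1–C2 and C3–C4: photoenolisation of a 2-methylbenzophenone and (4+2) addition to diisopropyl fumarate on a chiral titanium TADDOLate. This sets C1, C2 and C3.
4. Benzophenone ⇐ oxidation of the carbinol made from a ring A aryllithium (from 4-methyl-2,6-dimethoxyphenol) and a ring C aldehyde (from syringaldehyde), both O-benzylated.
5. Ring order: rings A and C are bought, and ring B is the only ring formed.

Key step: step 6

Assumption: the TADDOL titanate is used as the enantiomer that leaves open the diene face leading to the (1R,2S,3R) cycloadduct; which one does so cannot be derived rigorously for this reactant pair, and either hand of the ligand is available from tartrate.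

## Route

Step 1
Reactants: 1 4-methyl-2,6-dimethoxyphenol
Product: 2 2-(benzyloxy)-1,3-dimethoxy-5-methylbenzene
Conditions: BnBr, K2CO3, DMF, 60 °C
Reagents that add atoms: benzyl bromide, BrCc1ccccc1
Why: Williamson ether synthesis, in which the phenoxide is alkylated on oxygen by the benzylic bromide; the benzyl ether should tolerate aryllithium, light, titanium alkoxide and hydride and leaves by hydrogenolysis at the end.

Step 2
Reactants: 2 2-(benzyloxy)-1,3-dimethoxy-5-methylbenzene
Product: 3 2-(benzyloxy)-4-bromo-1,3-dimethoxy-5-methylbenzene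
Conditions: NBS, MeCN, 0 °C, dark
Reagents that add atoms: N-bromosuccinimide, O=C1CCC(=O)N1Br
Why: Electrophilic aromatic bromination, in which the two free ring positions are equivalent (each ortho to one methoxy group, para to the other and next to CH3), so only one monobromide can form, and ionic conditions in the dark avoid radical attack on the methyl group.

Step 3
Reactants: 4 syringaldehyde (4-hydroxy-3,5-dimethoxybenzaldehyde)
Product: 5 4-(benzyloxy)-3,5-dimethoxybenzaldehyde
Conditions: BnBr, K2CO3, DMF, 60 °C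
Reagents that add atoms: benzyl bromide, BrCc1ccccc1
Why: Williamson ether synthesis on the acidic para-formyl phenol, with the aldehyde inert to carbonate base.

Step 4
Reactants: 3 2-(benzyloxy)-4-bromo-1,3-dimethoxy-5-methylbenzene; 5 4-(benzyloxy)-3,5-dimethoxybenzaldehyde
Product: 7 (±)-[4-(benzyloxy)-3,5-dimethoxyphenyl][3-(benzyloxy)-2,4-dimethoxy-6-methylphenyl]methanol, via aryllithium 6 (not isolated)
Conditions: n-BuLi, THF, −78 °C; then 5, −78 → 0 °C; H2O
Reagents that add atoms: none
Why: Bromine–lithium exchange followed by 1,2-addition to a non-enolisable aldehyde, in which exchange at −78 °C outruns deprotonation of the CH3 and OCH2Ph groups, the carbinol centre may be racemic because step 5 erases it, and no Lewis acid is present that could cleave the benzyl ethers or the methoxy group next to the future carbonyl.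

Step 5
Reactants: 7 (±)-[4-(benzyloxy)-3,5-dimethoxyphenyl][3-(benzyloxy)-2,4-dimethoxy-6-methylphenyl]methanol
Product: 8 [4-(benzyloxy)-3,5-dimethoxyphenyl][3-(benzyloxy)-2,4-dimethoxy-6-methylphenyl]methanone
Conditions: IBX, DMSO–THF, 20 °C
Reagents that add atoms: none
Why: IBX oxidation of a secondary diaryl carbinol, whose neutral conditions at ambient temperature spare the acid-labile electron-rich benzhydrol, the benzyl ethers and the aryl methyl group.

Step 6
Reactants: 8 [4-(benzyloxy)-3,5-dimethoxyphenyl][3-(benzyloxy)-2,4-dimethoxy-6-methylphenyl]methanone; 9 diisopropyl fumarate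
Product: 11 diisopropyl (1R,2S,3R)-7-(benzyloxy)-1-[4-(benzyloxy)-3,5-dimethoxyphenyl]-1-hydroxy-6,8-dimethoxy-1,2,3,4-tetrahydronaphthalene-2,3-dicarboxylate (2,3-trans; OH cis to the C2 ester), via photoenol 10 (not isolated)
Conditions: Ti(OiPr)4, TADDOL of the sense that gives (1R,2S,3R)-11, 4 Å MS, toluene, 20 °C; then 8, 9 (excess), hν (365 nm), Ar, 10–20 °C; aq NaHCO3
Reagents that add atoms: none
Why: Proposed new method: excitation of 8 and 1,5-hydrogen transfer from the C4 methyl group to the carbonyl oxygen give, after bond rotation in the biradical, the long-lived photoenol 10 whose OH points outward to C8–OMe (formally Z here, because C8 bears oxygen), and this o-quinodimethane, taken up as an alkoxide by the TADDOL titanate, adds suprafacially to 9, which is held on the same metal by one ester carbonyl. The closest known reactions are the racemic trapping of 2-methylbenzophenone photoenols by fumarates and the Ti(OiPr)4/TADDOL-controlled enantioselective photoenolisation/Diels–Alder reaction of 2-methylbenzaldehydes with enones; new is the pairing of a diaryl ketone and a simple diester under that control. Ring B closes by an intermolecular, concerted (4+2) cycloaddition that forms C1–C2 and C3–C4 together and is driven by rearomatisation of ring A. C2 and C3 come out trans because the E geometry of 9 is transferred suprafacially, C1 carries OH cis to the C2 ester because an outward diene substituent and an endo dienophile substituent end on the same face, and the absolute sense of all three is set by the diene face that the aryl groups of the TADDOLate leave open. The step needs the ester next to C1 endo and one diene face; the C1–O–Ti···O=C bridge, stiffened by chelation of the neighbouring C8–OMe, should secure both, and regiochemistry does not arise since 9 is twofold symmetric. Isopropyl esters make any alkoxide exchange with Ti(OiPr)4 degenerate.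

Step 7
Reactants: 11 diisopropyl (1R,2S,3R)-7-(benzyloxy)-1-[4-(benzyloxy)-3,5-dimethoxyphenyl]-1-hydroxy-6,8-dimethoxy-1,2,3,4-tetrahydronaphthalene-2,3-dicarboxylate
Product: 12 (1R,2R,3R)-7-(benzyloxy)-1-[4-(benzyloxy)-3,5-dimethoxyphenyl]-2,3-bis(hydroxymethyl)-6,8-dimethoxy-1,2,3,4-tetrahydronaphthalen-1-ol
Conditions: LiAlH4, THF, 0 → 20 °C; then H2O
Reagents that add atoms: none
Why: LiAlH4 ester reduction, which turns both isopropyl esters into the primary alcohols C9 and C10 without touching C1–C3, as 3-hydroxy-3,3-diarylpropanoates are known to give 1,3-diols; the covalent aluminium alkoxide at C1 should resist retro-aldol cleavage at low temperature.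

Step 8
Reactants: 12 (1R,2R,3R)-7-(benzyloxy)-1-[4-(benzyloxy)-3,5-dimethoxyphenyl]-2,3-bis(hydroxymethyl)-6,8-dimethoxy-1,2,3,4-tetrahydronaphthalen-1-ol
Product: 13 (1R,2R,3R)-7-(benzyloxy)-1-[4-(benzyloxy)-3,5-dimethoxyphenyl]-2,3-bis{[(diisopropylsilyl)oxy]methyl}-6,8-dimethoxy-1,2,3,4-tetrahydronaphthalen-1-ol
Conditions: iPr2SiHCl, imidazole, CH2Cl2, 0 °C
Reagents that add atoms: chlorodiisopropylsilane, CC(C)[SiH](Cl)C(C)C
Why: Chemoselective O-silylation with a silyl chloride and imidazole, in which the two primary hydroxyls react far faster than the crowded tertiary diaryl carbinol, so that an Si–H donor is placed on O9 and no stereocentre is touched.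

Step 9
Reactants: 13 (1R,2R,3R)-7-(benzyloxy)-1-[4-(benzyloxy)-3,5-dimethoxyphenyl]-2,3-bis{[(diisopropylsilyl)oxy]methyl}-6,8-dimethoxy-1,2,3,4-tetrahydronaphthalen-1-ol
Product: 16 [(1S,2R,3R)-7-(benzyloxy)-1-[4-(benzyloxy)-3,5-dimethoxyphenyl]-6,8-dimethoxy-1,2,3,4-tetrahydronaphthalene-2,3-diyl]dimethanol, via C1 carbocation 14 (not isolated), via silyl trifluoroacetate 15 (not isolated)
Conditions: CF3CO2H, CH2Cl2, −40 → 0 °C; then aq HCl, THF, 20 °C
Reagents that add atoms: none
Why: Tether-directed (intramolecular) ionic hydrogenation, in which CF3CO2H ionises the doubly benzylic C1–OH to 14 and the Si–H on O9 reaches C1 through a six-membered transition state on the face of C9, placing H cis to C9 and leaving ring C trans to it (1S) faster than the C2 proton is lost, while the O10 silyl ether on the other face can at most cap the cation reversibly through oxygen, and aqueous acid then hydrolyses the silicon groups of 15.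

Step 10
Reactants: 16 [(1S,2R,3R)-7-(benzyloxy)-1-[4-(benzyloxy)-3,5-dimethoxyphenyl]-6,8-dimethoxy-1,2,3,4-tetrahydronaphthalene-2,3-diyl]dimethanol
Product: 17 (1S,2R,3R)-lyoniresinol (CNP0153696.1)
Conditions: H2 (1 atm), Pd/C, EtOAc–MeOH, 20 °C
Reagents that add atoms: none
Why: Catalytic hydrogenolysis of the two aryl benzyl ethers, under which the diarylmethine C1–H, the methyl ethers and the primary alcohols are inert, so the three stereocentres pass unchanged into the target.

## Compound list

1 | 4-methyl-2,6-dimethoxyphenol | Cc1cc(OC)c(O)c(OC)c1 | starting material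
2 | 2-(benzyloxy)-1,3-dimethoxy-5-methylbenzene | Cc1cc(OC)c(OCc2ccccc2)c(OC)c1 | intermediate
3 | 2-(benzyloxy)-4-bromo-1,3-dimethoxy-5-methylbenzene | Cc1cc(OC)c(OCc2ccccc2)c(OC)c1Br | intermediate
4 | syringaldehyde | COc1cc(C=O)cc(OC)c1O | starting material
5 | 4-(benzyloxy)-3,5-dimethoxybenzaldehyde | COc1cc(C=O)cc(OC)c1OCc1ccccc1 | intermediate
6 | [3-(benzyloxy)-2,4-dimethoxy-6-methylphenyl]lithium (not isolated) | Cc1cc(OC)c(OCc2ccccc2)c(OC)c1[Li] | intermediate
7 | (±)-[4-(benzyloxy)-3,5-dimethoxyphenyl][3-(benzyloxy)-2,4-dimethoxy-6-methylphenyl]methanol | COc1cc(C(O)c2c(C)cc(OC)c(OCc3ccccc3)c2OC)cc(OC)c1OCc1ccccc1 | intermediate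
8 | [4-(benzyloxy)-3,5-dimethoxyphenyl][3-(benzyloxy)-2,4-dimethoxy-6-methylphenyl]methanone | COc1cc(C(=O)c2c(C)cc(OC)c(OCc3ccccc3)c2OC)cc(OC)c1OCc1ccccc1 | intermediate
9 | diisopropyl fumarate | CC(C)OC(=O)/C=C/C(=O)OC(C)C | starting material
10 | photoenol, (Z)-[3-(benzyloxy)-2,4-dimethoxy-6-methylidenecyclohexa-2,4-dien-1-ylidene][4-(benzyloxy)-3,5-dimethoxyphenyl]methanol, OH on the side of C8–OMe (not isolated) | C=C1C=C(OC)C(OCc2ccccc2)=C(OC)/C1=C(\O)c1cc(OC)c(OCc2ccccc2)c(OC)c1 | intermediate
11 | diisopropyl (1R,2S,3R)-7-(benzyloxy)-1-[4-(benzyloxy)-3,5-dimethoxyphenyl]-1-hydroxy-6,8-dimethoxy-1,2,3,4-tetrahydronaphthalene-2,3-dicarboxylate | COc1cc([C@@]2(O)c3c(cc(OC)c(OCc4ccccc4)c3OC)C[C@@H](C(=O)OC(C)C)[C@@H]2C(=O)OC(C)C)cc(OC)c1OCc1ccccc1 | intermediate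
12 | (1R,2R,3R)-7-(benzyloxy)-1-[4-(benzyloxy)-3,5-dimethoxyphenyl]-2,3-bis(hydroxymethyl)-6,8-dimethoxy-1,2,3,4-tetrahydronaphthalen-1-ol | COc1cc([C@@]2(O)c3c(cc(OC)c(OCc4ccccc4)c3OC)C[C@@H](CO)[C@@H]2CO)cc(OC)c1OCc1ccccc1 | intermediate
13 | 9,10-bis-O-(diisopropylsilyl) ether of 12 | COc1cc([C@@]2(O)c3c(cc(OC)c(OCc4ccccc4)c3OC)C[C@@H](CO[SiH](C(C)C)C(C)C)[C@@H]2CO[SiH](C(C)C)C(C)C)cc(OC)c1OCc1ccccc1 | intermediate
14 | C1 diarylmethyl cation derived from 13 (not isolated) | COc1cc([C+]2c3c(cc(OC)c(OCc4ccccc4)c3OC)C[C@@H](CO[SiH](C(C)C)C(C)C)[C@@H]2CO[SiH](C(C)C)C(C)C)cc(OC)c1OCc1ccccc1 | intermediate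
15 | (1S,2R,3R) C1–H compound with O9–Si(iPr)2(OCOCF3) and O10–SiH(iPr)2 (not isolated) | COc1cc([C@H]2c3c(cc(OC)c(OCc4ccccc4)c3OC)C[C@@H](CO[SiH](C(C)C)C(C)C)[C@@H]2CO[Si](OC(=O)C(F)(F)F)(C(C)C)C(C)C)cc(OC)c1OCc1ccccc1 | intermediate
16 | [(1S,2R,3R)-7-(benzyloxy)-1-[4-(benzyloxy)-3,5-dimethoxyphenyl]-6,8-dimethoxy-1,2,3,4-tetrahydronaphthalene-2,3-diyl]dimethanol | COc1cc([C@H]2c3c(cc(OC)c(OCc4ccccc4)c3OC)C[C@@H](CO)[C@@H]2CO)cc(OC)c1OCc1ccccc1 | intermediate
17 | (1S,2R,3R)-lyoniresinol | COc1cc([C@H]2c3c(cc(OC)c(O)c3OC)C[C@@H](CO)[C@@H]2CO)cc(OC)c1O | target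

Total step count: 10. Longest linear sequence: 9 steps (1, 2, 4, 5, 6, 7, 8, 9, 10).

## Steps most likely to fail

**1. Step 6.** Several things may go wrong.
- A simple diester may bind the titanate only weakly, so an unbound background cycloaddition with poor facial and endo selectivity could compete.
- The inward-pointing ring C slows the addition. Reketonisation of the dienol, its electrocyclic closure, or sensitised E/Z isomerisation of the dienophile may then take over.

The fallback uses known auxiliary-controlled photoenol Diels–Alder chemistry. It sets out from 8 and comes back at 12. Fumaryl chloride is esterified with methyl (S)-lactate (Et3N, CH2Cl2) to give bis[(2S)-1-methoxy-1-oxopropan-2-yl] fumarate F1. Ketone 8 is irradiated (365 nm, toluene, no titanium) with F1. The dienol hydroxyl hydrogen-bonds to a lactate carbonyl, which should direct endo addition to one dienophile face and give the bis-lactyl (1R,2S,3R) adduct F2. Minor diastereomers are removed from F2 by crystallisation or chromatography, so optical purity no longer depends on a catalyst. LiAlH4 in THF then reduces all four ester groups of F2 to triol 12. Methyl (R)-lactate would be used if the (S) series proves mismatched.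

**2. Step 9.** Three processes may compete with the intended hydride transfer.
- Loss of the C2 proton from the cation, with scrambling of C2 on reprotonation.
- Hydride transfer from the O10 tether to the lower face.
- Acid cleavage of the silyl ethers before ionisation.

The fallback sets out from 11 and comes back at 16. Hydroxy diester 11 is treated with excess Et3SiH and BF3·OEt2 in CH2Cl2 at −78 → −20 °C. This is an intermolecular ionic hydrogenation at the diester stage. The facial choice then rests on pseudoaxial hydride attack on the half-chair that holds both esters pseudoequatorial, and the excess silane is meant to outrun dehydration. It should give diisopropyl (1S,2R,3R)-7-(benzyloxy)-1-[4-(benzyloxy)-3,5-dimethoxyphenyl]-6,8-dimethoxy-1,2,3,4-tetrahydronaphthalene-2,3-dicarboxylate F3. LiAlH4 in THF reduces F3 to 16.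

**3. Step 7.** The C1 alkoxide may open ring B by retro-aldol cleavage before the hindered C2 ester is reduced. The fallback sets out from 11 and comes back at 12. The tertiary hydroxyl is capped under neutral conditions with N-(trimethylsilyl)imidazole to give the C1 trimethylsilyl ether diester F4, so no alkoxide can form at C1. DIBAL-H in toluene at −78 → 0 °C reduces both esters to the C1-silylated diol F5. K2CO3 in MeOH at 20 °C removes the trimethylsilyl group and gives triol 12.

## Further compounds

F1 | step 6 | bis[(2S)-1-methoxy-1-oxopropan-2-yl] (E)-but-2-enedioate | COC(=O)[C@H](C)OC(=O)/C=C/C(=O)O[C@@H](C)C(=O)OC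
F2 | step 6 | bis[(2S)-1-methoxy-1-oxopropan-2-yl] (1R,2S,3R)-7-(benzyloxy)-1-[4-(benzyloxy)-3,5-dimethoxyphenyl]-1-hydroxy-6,8-dimethoxy-1,2,3,4-tetrahydronaphthalene-2,3-dicarboxylate | COc1cc([C@@]2(O)c3c(cc(OC)c(OCc4ccccc4)c3OC)C[C@@H](C(=O)O[C@@H](C)C(=O)OC)[C@@H]2C(=O)O[C@@H](C)C(=O)OC)cc(OC)c1OCc1ccccc1
F3 | step 9 | diisopropyl (1S,2R,3R)-7-(benzyloxy)-1-[4-(benzyloxy)-3,5-dimethoxyphenyl]-6,8-dimethoxy-1,2,3,4-tetrahydronaphthalene-2,3-dicarboxylate | COc1cc([C@H]2c3c(cc(OC)c(OCc4ccccc4)c3OC)C[C@@H](C(=O)OC(C)C)[C@@H]2C(=O)OC(C)C)cc(OC)c1OCc1ccccc1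
F4 | step 7 | diisopropyl (1R,2S,3R)-7-(benzyloxy)-1-[4-(benzyloxy)-3,5-dimethoxyphenyl]-6,8-dimethoxy-1-[(trimethylsilyl)oxy]-1,2,3,4-tetrahydronaphthalene-2,3-dicarboxylate | COc1cc([C@@]2(O[Si](C)(C)C)c3c(cc(OC)c(OCc4ccccc4)c3OC)C[C@@H](C(=O)OC(C)C)[C@@H]2C(=O)OC(C)C)cc(OC)c1OCc1ccccc1
F5 | step 7 | [(1R,2R,3R)-7-(benzyloxy)-1-[4-(benzyloxy)-3,5-dimethoxyphenyl]-6,8-dimethoxy-1-[(trimethylsilyl)oxy]-1,2,3,4-tetrahydronaphthalene-2,3-diyl]dimethanol | COc1cc([C@@]2(O[Si](C)(C)C)c3c(cc(OC)c(OCc4ccccc4)c3OC)C[C@@H](CO)[C@@H]2CO)cc(OC)c1OCc1ccccc1
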